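**Plan**
- Retrosynthesis: the seven benzyl ethers come off last. The tetrahydrofuran is cut at O1–C5 to an open-chain 1,2,4-triol, then the ring B–ring C biaryl bond (Suzuki–Miyaura), then the tetralin C4–C4a bond (Friedel–Crafts). Both halves go back to one γ-aryl lactone, made by an aldol C2–C3 bond formation from 5-bromovanillin.
- Enabling feature: in the tetrahydrofuran (O1, C2 bearing ring B, C3 bearing CH2OH, C4 bearing OH and the isovanillyl CH2, C5) only C5 is not a stereocentre. O-alkylation at C5 therefore closes the ring without touching the C2–C3–C4 triad.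
- Forward order: common lactone 11; isovanillyl arm (alkylation, hydroxylation, borylation); vanillyl arm (alkylation, hydroxylation, reduction, acid closure of the tetralin carbocycle); biaryl coupling; hydride opening of the lactone; tetrahydrofuran closure; hydrogenolysis.
- Stereochemistry: C2 and C3 (and tetralin C3) come from an auxiliary-controlled syn-aldol. Both tertiary carbinols come from enolate hydroxylation anti to the neighbouring CH2OBn on the lactone ring. The tetralin benzylic centre comes from an all-equatorial Friedel–Crafts closure. The two halves have the same configuration at the CH(CH2O)–C(OH) pair, so one lactone serves both.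

Key step: step 19

Remark: in the text (not in the systematic names) O1 and C2–C5 are the tetrahydrofuran atoms of the target, C5 being the lactone carbonyl carbon in the lactones 8–11, 14–18, 21–24 and 28. For the tetralin, C1 is the ring CH2, C2 the carbinol carbon, C3 the CH(CH2O) carbon and C4 the aryl-bearing carbon. Salts formed by simple O–H or N–H deprotonation are not numbered separately; boron and alkali-metal enolates are. Benzyl alcohols 12 and 19 are taken as purchasable.

**Route**

Step 1
Reactants: 1 5-bromovanillin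
Product: 2 4-(benzyloxy)-3-bromo-5-methoxybenzaldehyde
Conditions: BnBr, K2CO3, DMF, 60 °C
Reagents that add atoms: benzyl bromide, BrCc1ccccc1
Why: Williamson O-benzylation of the phenoxide; the aldehyde and the aryl bromide are inert to carbonate.

Step 2
Reactants: 3 (4S)-4-benzyl-1,3-oxazolidin-2-one; 4 methyl 4-chloro-4-oxobutanoate
Product: 5 succinate imide
Conditions: n-BuLi, THF, −78 °C; then 4, −78 to 0 °C
Reagents that add atoms: none
Why: N-acylation of the lithiated oxazolidinone by the acid chloride, which is far more electrophilic than the methyl ester at this temperature.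

Step 3
Reactants: 5 succinate imide; 2 4-(benzyloxy)-3-bromo-5-methoxybenzaldehyde
Product: 8 trans-lactone imide, via dibutylboron enolate 6 (not isolated), via boron aldolate 7 (not isolated)
Conditions: Bu2BOTf, iPr2NEt, CH2Cl2, 0 °C; 2, −78 °C to rt; pH 7 buffer, MeOH, H2O2, 0 °C
Reagents that add atoms: none
Why: Evans syn-aldol followed by lactonisation: only the imide carbonyl is enolised, to the (Z)-boron enolate, which adds through a Zimmerman–Traxler chair on the face away from the auxiliary benzyl group and sets the future C2 (S) and C3 (R) syn; the aldolate oxygen then closes onto the methyl ester to give the 2,3-trans γ-lactone.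

Step 4
Reactants: 8 trans-lactone imide
Product: 9 lactone carboxylic acid
Conditions: LiOH, H2O2, THF/H2O, 0 °C; Na2SO3; 1 M HCl
Reagents that add atoms: hydrogen peroxide (as lithium hydroperoxide), OO
Why: Hydroperoxide attacks the exocyclic imide carbonyl (standard auxiliary removal) and sulfite reduces the peracid; any lactone opened by hydroxide recloses on acidification and no stereocentre is touched.

Step 5
Reactants: 9 lactone carboxylic acid
Product: 10 hydroxymethyl lactone
Conditions: BH3·SMe2, THF, 0 °C to rt; MeOH quench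
Reagents that add atoms: none
Why: Borane reduces a carboxylic acid much faster than a γ-lactone, the usual chemoselective route from lactone acids of this kind to hydroxymethyl lactones.

Step 6
Reactants: 10 hydroxymethyl lactone
Product: 11 common benzyloxymethyl lactone
Conditions: BnBr, Ag2O, CH2Cl2, rt, dark
Reagents that add atoms: benzyl bromide, BrCc1ccccc1
Why: Ag2O-promoted benzylation proceeds without a free alkoxide, so translactonisation onto the primary oxygen and epimerisation are avoided.

Step 7
Reactants: 12 [3-(benzyloxy)-4-methoxyphenyl]methanol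
Product: 13 3-(benzyloxy)-4-methoxybenzyl bromide
Conditions: PBr3, Et2O, 0 °C
Reagents that add atoms: phosphorus tribromide, BrP(Br)Br
Why: Bromination of an electron-rich benzylic alcohol through its phosphite ester; the bromide is used directly.

Step 8
Reactants: 11 common benzyloxymethyl lactone; 13 3-(benzyloxy)-4-methoxybenzyl bromide
Product: 15 isovanillyl lactone, via lithium enolate 14 (not isolated)
Conditions: LiN(SiMe3)2, THF, −78 °C; then 13, −78 to −30 °C
Reagents that add atoms: none
Why: Alkylation of the lactone enolate by a reactive benzylic bromide; the electrophile should enter at C4 anti to the CH2OBn group on C3 (3,4-trans in the lactone), although this centre becomes planar again in step 9.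

Step 9
Reactants: 15 isovanillyl lactone
Product: 17 isovanillyl hydroxy lactone, via potassium enolate 16 (not isolated)
Conditions: KN(SiMe3)2, THF, −78 °C; then 3-phenyl-2-(phenylsulfonyl)oxaziridine, −78 °C; aq. NH4Cl
Reagents that add atoms: 3-phenyl-2-(phenylsulfonyl)oxaziridine, O=S(=O)(N1OC1c1ccccc1)c1ccccc1
Why: Davis hydroxylation of the tetrasubstituted enolate: oxygen is delivered to the face anti to the adjacent CH2OBn group (the usual 1,2-induction of β-substituted butyrolactone enolates), which should put the new hydroxyl trans to CH2OBn and the isovanillyl group cis, i.e. C4 (S).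

Step 10
Reactants: 17 isovanillyl hydroxy lactone
Product: 18 lactone pinacol boronate
Conditions: B2pin2, Pd(dppf)Cl2, KOAc, 1,4-dioxane, 85 °C
Reagents that add atoms: bis(pinacolato)diboron, CC1(C)OB(OC1(C)C)B1OC(C)(C)C(C)(C)O1
Why: Miyaura borylation of the aryl bromide; the weak base KOAc leaves the hydroxy lactone and the benzyl ethers alone.

Step 11
Reactants: 19 [4-(benzyloxy)-3-methoxyphenyl]methanol
Product: 20 4-(benzyloxy)-3-methoxybenzyl bromide
Conditions: PBr3, Et2O, 0 °C
Reagents that add atoms: phosphorus tribromide, BrP(Br)Br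
Why: Same benzylic bromination as in step 7.

Step 12
Reactants: 11 common benzyloxymethyl lactone; 20 4-(benzyloxy)-3-methoxybenzyl bromide
Product: 22 vanillyl lactone, via sodium enolate 21 (not isolated)
Conditions: NaN(SiMe3)2, THF, −78 °C; then 20, −78 to −30 °C
Reagents that add atoms: none
Why: Enolate alkylation of a β-substituted butyrolactone, here through the more nucleophilic sodium enolate so that the readily ionised para-alkoxybenzyl bromide is consumed at low temperature; the electrophile enters anti to the CH2OBn group and the new centre is erased again in step 13.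

Step 13
Reactants: 22 vanillyl lactone
Product: 24 vanillyl hydroxy lactone, via potassium enolate 23 (not isolated)
Conditions: KN(SiMe3)2, THF, −78 °C; then 3-phenyl-2-(phenylsulfonyl)oxaziridine, −78 °C; aq. NH4Cl
Reagents that add atoms: 3-phenyl-2-(phenylsulfonyl)oxaziridine, O=S(=O)(N1OC1c1ccccc1)c1ccccc1
Why: Davis hydroxylation anti to the CH2OBn group as in step 9, which should set the carbinol centre that becomes tetralin C2 (S).

Step 14
Reactants: 24 vanillyl hydroxy lactone
Product: 25 bromo triol
Conditions: LiBH4, THF, 0 °C to rt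
Reagents that add atoms: none
Why: LiBH4 reduces the lactone to the primary and benzylic alcohols without touching the aryl bromide or any stereocentre.

Step 15
Reactants: 25 bromo triol
Product: 26 tetralin diol
Conditions: CF3CO2H, CH2Cl2, 0 °C; aq. NaHCO3
Reagents that add atoms: none
Why: Intramolecular Friedel–Crafts alkylation, the known acid-induced conversion of benzylic lignan alcohols into aryltetralins: the para-alkoxybenzylic alcohol ionises and the vanillyl ring attacks para to its methoxy group (6-membered ring), hydroxyl capture of the cation being reversible and arylation not; a chair-like closure with aryl, CH2OBn and CH2OH all equatorial should set tetralin C4 (S) trans to C3.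

Step 16
Reactants: 26 tetralin diol
Product: 27 tetralin bromide
Conditions: NaH (1.1 equiv), BnBr, Bu4NI (cat.), THF, 0 °C to rt
Reagents that add atoms: benzyl bromide, BrCc1ccccc1
Why: Williamson benzylation with one equivalent of base is selective for the primary alkoxide over the hindered tertiary one, and it blocks the only other primary hydroxyl before the sulfonylation of step 19.

Step 17
Reactants: 18 lactone pinacol boronate; 27 tetralin bromide
Product: 28 biaryl lactone
Conditions: Pd(OAc)2, SPhos, K3PO4, toluene/H2O, 90 °C; dilute acid work-up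
Reagents that add atoms: none
Why: Suzuki–Miyaura coupling with an electron-rich biaryl phosphine, the standard answer to two ortho-alkoxylated partners; the axis carries one ortho substituent per ring and rotates freely, and any lactone opened by the base recloses on work-up or converges on 29 in step 18 anyway.

Step 18
Reactants: 28 biaryl lactone
Product: 29 biaryl triol
Conditions: LiAlH4, THF, 0 °C
Reagents that add atoms: none
Why: Hydride reduction of the lactone gives the C2, C4, C5 triol with C2, C3 and C4 unchanged; benzyl ethers and the tetralin alcohol are inert.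

Step 19
Reactants: 29 biaryl triol
Product: 32 hepta-O-benzyl ether of the target, via primary sulfonate 30 (not isolated), via epoxide 31 (not isolated)
Conditions: 2,4,6-iPr3C6H2SO2Cl, Et3N, DMAP (cat.), CH2Cl2, 0 °C to rt; then KOtBu, THF, 0 °C to rt
Reagents that add atoms: none
Why: The bulky sulfonyl chloride should esterify only the primary C5 hydroxyl (the C2 carbinol is secondary and flanked by ring B and C3, the two tertiary hydroxyls are inert) to give 30; with KOtBu the C4 alkoxide displaces the sulfonate (3-exo-tet) to the 2,2-disubstituted epoxide 31, and the C2 benzylic alkoxide then opens it at the CH2 terminus, forming O1–C5. The closest known reactions are the base-induced conversion of 6-O-sulfonyl or 5,6-anhydro hexoses into 3,6-anhydro sugars and the Williamson closure of 1,4-diol monosulfonates to tetrahydrofurans. The ring closes in the 5-exo-tet mode if the alkoxide attacks the sulfonate directly, and in the epoxide-opening mode usually called 5-endo (attack at the distal epoxide carbon) via 31; both give the same product. No stereocentre is created: C5 is a CH2 group, the C4–O bond is never broken and C2 reacts through its oxygen, so the (2S,3R,4S) triad set on the lactone is carried over unchanged. The step needs attack of the C2 oxygen at C5 rather than C4 and no participation of other hydroxyls; this is secured by the fully substituted C4 (no SN2, oxetane disfavoured), the benzyl ethers on every other primary oxygen and the inert tetralin alcohol. The basic medium never generates the C2 benzylic cation, which would epimerise C2 or alkylate the isovanillyl ring.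

Step 20
Reactants: 32 hepta-O-benzyl ether of the target
Product: 33 CNP0252244.1
Conditions: H2 (1 atm), Pd/C, EtOAc, rt
Reagents that add atoms: none
Why: Hydrogenolysis of the four aryl and three alkyl benzyl ethers under neutral conditions; benzyl ethers should be cleaved much faster than the cyclic secondary C2–O1 benzylic ether, and the reaction is stopped once the last benzyl group is gone.

**Compound list**

1 | 5-bromovanillin (3-bromo-4-hydroxy-5-methoxybenzaldehyde) | COc1cc(C=O)cc(Br)c1O | starting material
2 | 4-(benzyloxy)-3-bromo-5-methoxybenzaldehyde | O=Cc1cc(OC)c(OCc2ccccc2)c(Br)c1 | intermediate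
3 | (4S)-4-benzyl-1,3-oxazolidin-2-one | O=C1N[C@@H](Cc2ccccc2)CO1 | starting material
4 | methyl 4-chloro-4-oxobutanoate | COC(=O)CCC(Cl)=O | starting material
5 | methyl 4-[(4S)-4-benzyl-2-oxo-1,3-oxazolidin-3-yl]-4-oxobutanoate | COC(=O)CCC(=O)N1[C@@H](Cc2ccccc2)COC1=O | intermediate
6 | (Z)-dibutylboron enolate of 5 (formed in the flask) | COC(=O)C/C=C(\OB(CCCC)CCCC)N1[C@@H](Cc2ccccc2)COC1=O | intermediate
7 | dibutylboron syn-aldolate of 5 and 2 (formed in the flask) | COC(=O)C[C@H](C(=O)N1[C@@H](Cc2ccccc2)COC1=O)[C@H](OB(CCCC)CCCC)c1cc(OC)c(OCc2ccccc2)c(Br)c1 | intermediate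
8 | (4S)-4-benzyl-3-{[(2S,3S)-2-[4-(benzyloxy)-3-bromo-5-methoxyphenyl]-5-oxooxolan-3-yl]carbonyl}-1,3-oxazolidin-2-one | O=C1C[C@H](C(=O)N2[C@@H](Cc3ccccc3)COC2=O)[C@@H](c2cc(OC)c(OCc3ccccc3)c(Br)c2)O1 | intermediate
9 | (2S,3S)-2-[4-(benzyloxy)-3-bromo-5-methoxyphenyl]-5-oxooxolane-3-carboxylic acid | O=C1C[C@H](C(=O)O)[C@@H](c2cc(OC)c(OCc3ccccc3)c(Br)c2)O1 | intermediate
10 | (4R,5S)-5-[4-(benzyloxy)-3-bromo-5-methoxyphenyl]-4-(hydroxymethyl)oxolan-2-one | O=C1C[C@H](CO)[C@@H](c2cc(OC)c(OCc3ccccc3)c(Br)c2)O1 | intermediate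
11 | (4R,5S)-5-[4-(benzyloxy)-3-bromo-5-methoxyphenyl]-4-[(benzyloxy)methyl]oxolan-2-one | O=C1C[C@H](COCc2ccccc2)[C@@H](c2cc(OC)c(OCc3ccccc3)c(Br)c2)O1 | intermediate
12 | [3-(benzyloxy)-4-methoxyphenyl]methanol | COc1ccc(CO)cc1OCc1ccccc1 | starting material
13 | 3-(benzyloxy)-4-methoxybenzyl bromide | COc1ccc(CBr)cc1OCc1ccccc1 | intermediate
14 | lithium enolate of 11 (formed in the flask) | [Li]OC1=C[C@H](COCc2ccccc2)[C@@H](c2cc(OC)c(OCc3ccccc3)c(Br)c2)O1 | intermediate
15 | (3S,4R,5S)-5-[4-(benzyloxy)-3-bromo-5-methoxyphenyl]-3-[3-(benzyloxy)-4-methoxybenzyl]-4-[(benzyloxy)methyl]oxolan-2-one | COc1ccc(C[C@@H]2C(=O)O[C@H](c3cc(OC)c(OCc7ccccc7)c(Br)c3)[C@H]2COCc7ccccc7)cc1OCc7ccccc7 | intermediate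
16 | potassium enolate of 15 (formed in the flask) | COc1ccc(CC2=C(O[K])O[C@H](c3cc(OC)c(OCc7ccccc7)c(Br)c3)[C@H]2COCc7ccccc7)cc1OCc7ccccc7 | intermediate
17 | (3S,4R,5S)-5-[4-(benzyloxy)-3-bromo-5-methoxyphenyl]-3-[3-(benzyloxy)-4-methoxybenzyl]-4-[(benzyloxy)methyl]-3-hydroxyoxolan-2-one | COc1ccc(C[C@@]2(O)C(=O)O[C@H](c3cc(OC)c(OCc7ccccc7)c(Br)c3)[C@H]2COCc7ccccc7)cc1OCc7ccccc7 | intermediate
18 | pinacol boronate of 17 (Br replaced by 4,4,5,5-tetramethyl-1,3,2-dioxaborolan-2-yl) | COc1ccc(C[C@@]2(O)C(=O)O[C@H](c3cc(OC)c(OCc7ccccc7)c(B8OC(C)(C)C(C)(C)O8)c3)[C@H]2COCc7ccccc7)cc1OCc7ccccc7 | intermediate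
19 | [4-(benzyloxy)-3-methoxyphenyl]methanol | COc1cc(CO)ccc1OCc1ccccc1 | starting material
20 | 4-(benzyloxy)-3-methoxybenzyl bromide | COc1cc(CBr)ccc1OCc1ccccc1 | intermediate
21 | sodium enolate of 11 (formed in the flask) | [Na]OC1=C[C@H](COCc2ccccc2)[C@@H](c2cc(OC)c(OCc3ccccc3)c(Br)c2)O1 | intermediate
22 | (3S,4R,5S)-5-[4-(benzyloxy)-3-bromo-5-methoxyphenyl]-3-[4-(benzyloxy)-3-methoxybenzyl]-4-[(benzyloxy)methyl]oxolan-2-one | COc1cc(C[C@@H]2C(=O)O[C@H](c3cc(OC)c(OCc7ccccc7)c(Br)c3)[C@H]2COCc7ccccc7)ccc1OCc7ccccc7 | intermediate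
23 | potassium enolate of 22 (formed in the flask) | COc1cc(CC2=C(O[K])O[C@H](c3cc(OC)c(OCc7ccccc7)c(Br)c3)[C@H]2COCc7ccccc7)ccc1OCc7ccccc7 | intermediate
24 | (3S,4R,5S)-5-[4-(benzyloxy)-3-bromo-5-methoxyphenyl]-3-[4-(benzyloxy)-3-methoxybenzyl]-4-[(benzyloxy)methyl]-3-hydroxyoxolan-2-one | COc1cc(C[C@@]2(O)C(=O)O[C@H](c3cc(OC)c(OCc7ccccc7)c(Br)c3)[C@H]2COCc7ccccc7)ccc1OCc7ccccc7 | intermediate
25 | (2S,3R,4S)-4-[4-(benzyloxy)-3-bromo-5-methoxyphenyl]-2-[4-(benzyloxy)-3-methoxybenzyl]-3-[(benzyloxy)methyl]butane-1,2,4-triol | COc1cc(C[C@@](O)(CO)[C@H](COCc7ccccc7)[C@H](O)c3cc(OC)c(OCc7ccccc7)c(Br)c3)ccc1OCc7ccccc7 | intermediate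
26 | (2S,3S,4S)-6-(benzyloxy)-4-[4-(benzyloxy)-3-bromo-5-methoxyphenyl]-3-[(benzyloxy)methyl]-2-(hydroxymethyl)-7-methoxy-1,2,3,4-tetrahydronaphthalen-2-ol | COc1cc(cc(Br)c1OCc1ccccc1)[C@H]1c2cc(OCc3ccccc3)c(OC)cc2C[C@@](O)(CO)[C@@H]1COCc1ccccc1 | intermediate
27 | (2S,3S,4S)-6-(benzyloxy)-4-[4-(benzyloxy)-3-bromo-5-methoxyphenyl]-2,3-bis[(benzyloxy)methyl]-7-methoxy-1,2,3,4-tetrahydronaphthalen-2-ol | COc1cc(cc(Br)c1OCc1ccccc1)[C@H]1c2cc(OCc3ccccc3)c(OC)cc2C[C@@](O)(COCc2ccccc2)[C@@H]1COCc1ccccc1 | intermediate
28 | biaryl lactone: hydroxy lactone 17 with its bromine replaced by the ring C carbon of tetralin 27 that carried bromine (lactone 3S,4R,5S; tetralin 2S,3S,4S) | COc1ccc(C[C@@]2(O)C(=O)O[C@H](c3cc(OC)c(OCc7ccccc7)c(-c4cc([C@H]5c6cc(OCc7ccccc7)c(OC)cc6C[C@@](O)(COCc7ccccc7)[C@@H]5COCc7ccccc7)cc(OC)c4OCc7ccccc7)c3)[C@H]2COCc7ccccc7)cc1OCc7ccccc7 | intermediate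
29 | biaryl triol: open-chain (2S,3R,4S)-butane-1,2,4-triol with C4 on ring B, C3 bearing CH2OBn and C2 bearing the O-benzylisovanillyl CH2; ring B joined to the benzylated tetralin half | COc1ccc(C[C@@](O)(CO)[C@H](COCc7ccccc7)[C@H](O)c3cc(OC)c(OCc7ccccc7)c(-c4cc([C@H]5c6cc(OCc7ccccc7)c(OC)cc6C[C@@](O)(COCc7ccccc7)[C@@H]5COCc7ccccc7)cc(OC)c4OCc7ccccc7)c3)cc1OCc7ccccc7 | intermediate
30 | primary 2,4,6-triisopropylbenzenesulfonate of 29 (formed in the flask) | COc1ccc(C[C@@](O)(COS(=O)(=O)c8c(C(C)C)cc(C(C)C)cc8C(C)C)[C@H](COCc7ccccc7)[C@H](O)c3cc(OC)c(OCc7ccccc7)c(-c4cc([C@H]5c6cc(OCc7ccccc7)c(OC)cc6C[C@@](O)(COCc7ccccc7)[C@@H]5COCc7ccccc7)cc(OC)c4OCc7ccccc7)c3)cc1OCc7ccccc7 | intermediate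
31 | C4–C5 epoxide with free C2 hydroxyl (formed in the flask) | COc1ccc(C[C@@]8(CO8)[C@H](COCc7ccccc7)[C@H](O)c3cc(OC)c(OCc7ccccc7)c(-c4cc([C@H]5c6cc(OCc7ccccc7)c(OC)cc6C[C@@](O)(COCc7ccccc7)[C@@H]5COCc7ccccc7)cc(OC)c4OCc7ccccc7)c3)cc1OCc7ccccc7 | intermediate
32 | hepta-O-benzyl ether of the target (tetrahydrofuran 2S,3R,4S; both tertiary hydroxyls free) | COc1ccc(C[C@@]2(O)CO[C@H](c3cc(OC)c(OCc7ccccc7)c(-c4cc([C@H]5c6cc(OCc7ccccc7)c(OC)cc6C[C@@](O)(COCc7ccccc7)[C@@H]5COCc7ccccc7)cc(OC)c4OCc7ccccc7)c3)[C@H]2COCc7ccccc7)cc1OCc7ccccc7 | intermediate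
33 | CNP0252244.1 | COc1ccc(C[C@@]2(O)CO[C@H](c3cc(OC)c(O)c(-c4cc([C@H]5c6cc(O)c(OC)cc6C[C@@](O)(CO)[C@@H]5CO)cc(OC)c4O)c3)[C@H]2CO)cc1O | target

**Totals and risks**

Total step count: 20. Longest linear sequence: 14 steps (1, 3–6, 12–20).

Most likely to fail:

1. Step 19. The sulfonylation may not discriminate cleanly between the primary C5 and the secondary C2 hydroxyl on this large polyol, or the closure may stall at the epoxide, which is then opened intermolecularly by tert-butoxide. Fallback from 28, rejoining at 32: the lactone carbonyl, which already holds the O1–C5 bond, is taken down to CH2 without opening the ring. i-Bu2AlH in CH2Cl2 at −78 °C should give the lactol F1, and Et3SiH with BF3·OEt2 at −78 °C should reduce the derived oxocarbenium ion to 32. The low temperature is needed so that only the lactol acetal ionises and not the C2 benzylic ether.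

2. Step 9 (step 13 shares the risk). Oxygen may be delivered to the enolate face syn to the CH2OBn group because the γ-aryl group on the other face weighs more than expected, or the enolate may add to the sulfonimine that the oxidant leaves behind. Fallback from 11, rejoining at 17: the order of the two enolate reactions is reversed. Hydroxylation of 11 (KN(SiMe3)2, the same oxaziridine) should give the 3-hydroxy lactone F2. Its dianion (LiN(iPr)2, 2.2 equiv, DMPU, THF, −78 °C) is then alkylated with 13, so the benzyl group enters last and takes the face that oxygen preferred, which gives the required isomer 17 if the ring shows the opposite facial bias. The same F2 with 20 would give 24.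

3. Step 15. The benzylic cation, less stabilised because ring C carries bromine, may be diverted by hydroxyl capture or fragmentation faster than it is arylated, and aryl benzyl ethers may be lost on prolonged acid exposure. Fallback from 24, rejoining at 26: the Friedel–Crafts closure is run at the lactone oxidation level. BF3·OEt2 in CH2Cl2 ionises the benzylic lactone C–O bond, the carboxylate being the only internal oxygen nucleophile and its return degenerate, so the vanillyl ring should capture the cation to give the tetralin hydroxy acid F3. BH3·SMe2 then reduces the acid to 26.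

Further compounds
F1 | step 19 | lactol of 28 (lactone C=O reduced to CH–OH, anomeric mixture, other centres as in 28) | COc1ccc(C[C@@]2(O)C(O)O[C@H](c3cc(OC)c(OCc7ccccc7)c(-c4cc([C@H]5c6cc(OCc7ccccc7)c(OC)cc6C[C@@](O)(COCc7ccccc7)[C@@H]5COCc7ccccc7)cc(OC)c4OCc7ccccc7)c3)[C@H]2COCc7ccccc7)cc1OCc7ccccc7
F2 | step 9 | 5-[4-(benzyloxy)-3-bromo-5-methoxyphenyl]-4-[(benzyloxy)methyl]-3-hydroxyoxolan-2-one, 4,5-trans, hydroxyl drawn cis to the benzyloxymethyl group (this centre is planarised again on dianion formation) | O=C1[C@H](O)[C@H](COCc2ccccc2)[C@@H](c2cc(OC)c(OCc3ccccc3)c(Br)c2)O1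
F3 | step 15 | (2S,3S,4S)-6-(benzyloxy)-4-[4-(benzyloxy)-3-bromo-5-methoxyphenyl]-3-[(benzyloxy)methyl]-2-hydroxy-7-methoxy-1,2,3,4-tetrahydronaphthalene-2-carboxylic acid | COc1cc(cc(Br)c1OCc1ccccc1)[C@H]1c2cc(OCc3ccccc3)c(OC)cc2C[C@@](O)(C(=O)O)[C@@H]1COCc1ccccc1
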